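Ring numbering used throughout: C1 carries the (E)-hept-1-enyl group, C2 the CH2OH group, C3 is a carbinol, C4 is the oxirane CH, C5 the quaternary oxirane carbon with the (E)-3-carboxybut-2-enyl chain, and C6 is the second carbinol. Compound numbers are those of the steps and of the compound list.

## Analysis of the target

Target 19 is one carbocycle: a cyclohexene (C1=C2) fused across C4–C5 to an oxirane, with every ring carbon substituted. It has four contiguous stereocentres, C3 to C6, in the configuration (3S,4R,5S,6R) by the ring numbering above. The two hydroxyl groups at C3 and C6 lie on the same face and the oxirane oxygen on the opposite face, so each carbinol is trans to the neighbouring oxirane C–O bond, and C5 is quaternary. C1=C2 is tetrasubstituted and conjugated with the E-heptenyl alkene; C2 carries a primary allylic alcohol and the C5 chain ends in an E α-methyl enoic acid. The sensitive points are the oxirane between two trans hydroxyls (epoxide migration in base, opening in acid) and the C6 carbinol, which is allylic to a diene and ionises readily. In addition, any precursor with a C4=C5 alkene and two allylic oxygens is one elimination away from a benzene ring. The difficulty lies in setting the absolute configuration without a chiral-pool handle, in building a quaternary oxirane carbon, and in telling four different alkenes apart during oxidation. The strategy rests on one feature: the C3 and C6 oxygens are cis and 1,4 across the ring, C1=C2 with a formyl-level carbon on C2 lies on one side, and C4–C5 (an alkene before it becomes the oxirane) on the other, with the C5 alkyl group para to C2. This is the pattern of a Diels–Alder adduct of a 2-alkynal (C1, C2) with an E,E-1,4-dioxygenated 2-alkyl diene (C3–C6).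

## Retrosynthetic reasoning

19 from 18 and 17. The last bonds dealt with are the two O–Si bonds and the ester O–CH3 bond. The ester is cleaved first (17 to 18), while both secondary carbinols are still silylated, because a free alkoxide at C3 sits anti to the C4–O bond of the oxirane and could migrate the epoxide. The silyl ethers are removed last under buffered fluoride (18 to 19).

17 from 16. The C2 hydroxymethyl group is traced back to a formyl group. The aldehyde is kept until after the oxidation of the ring because it withdraws electron density from C1=C2 and from the heptenyl alkene. The forward step is a 1,2-reduction that must spare the enoate ester and the oxirane.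

16 from 15. The two C–O bonds of the oxirane are cut, which leaves the isolated C4=C5 alkene of the cyclohexa-1,4-diene 15. Cutting here is right because both allylic silyloxy groups sit on one face and steer an external oxidant to the other. The forward step must pick this alkene out of four and must not let the diene aromatise.

15 from 5 and 14 (key disconnection). The C2–C3 and C1–C6 bonds are cut together. This opens the ring into the ynal 5 (C1, C2, the formyl carbon and the whole heptenyl chain) and the bis(silyloxy) diene 14 (C3–C6 with the complete side chain). No other pair of cuts removes the ring and both carbinol stereocentres at once while leaving fragments of this simplicity. The forward cycloaddition has to deliver the para regiochemistry, the cis relationship of C3 and C6, and one enantiomer.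

14 from 13. The C6–O silyl enol ether is traced back to the formyl group of the enal 13, with the C5=C4 alkene of 13 moving to C4=C3 on γ-deprotonation. An enal is chosen as precursor, not a saturated dialdehyde, because its s-trans conformation fixes the geometry of the new enol ether. The substituent on the α-carbon is expected to push the γ-silyloxy group outward.

13 from 11 and 12. The trisubstituted alkene of the enoate is cut by cross-metathesis logic into the allyl group of enal 11 and methyl methacrylate 12. This brings in the E-configured ester in one step from a bulk chemical and avoids an allylic halide of uncertain regiochemistry.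

11 from 7 and 8, and 7 from 6. The alkene of 11, which later becomes C4=C5 of the ring, is cut by aldol-condensation logic. The donor is pent-4-enal 6, used as its cyclohexylimine 7 (lithiated to 9, which gives aldolate 10), and the acceptor is the silyloxy aldehyde 8. This places ring C6 and C5 (from 6) next to ring C4 and C3 (from 8) with the oxygen pattern already in place.

5 from 2 and 1. The formyl carbon is removed from the acetylide 3 (through the adduct 4), and the triple bond is traced back through the dibromo-olefin 2 to (E)-oct-2-enal 1. The E alkene of the heptenyl chain is bought, not made.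

## Alternatives that were turned down

Alternative 1: Both carbinol C–O bonds are cut at once, leading from the epoxy endoperoxide A2 back to the benzene oxide A1 (ester on C1, silyloxymethyl on C2, side chain on C5). In the forward direction singlet oxygen would add as a dienophile across C3 and C6 of the cyclohexadiene part of A1, on the face away from the oxirane, and reduction of the O–O bond would give the cis diol. In its favour, one step sets both carbinols cis to each other and trans to the oxirane, and no separate epoxidation is needed. On relative stereocontrol and on the alkene-selection problem of step 8 it is stronger than the chosen route. Against it, A1 equilibrates with its oxepine valence tautomer, through which an unsymmetrical arene oxide loses its configuration, and it isomerises to phenols with traces of acid. The absolute configuration therefore cannot be stored in A1. A2 also carries an ester on C1, so the heptenyl chain must be built after the key step, two esters must be differentiated, and the tert-butyl ester would need acid with an oxirane present. The trisubstituted side-chain alkene offers allylic hydrogens for an ene reaction with singlet oxygen. The chosen strategy gives up that stereochemical economy. In return it offers catalyst control of the absolute configuration and a complete carbon skeleton directly after the ring-forming step.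

Alternative 2: The C1–C6 bond is cut, leading from the ring compound A4 to the open-chain epoxy aldehyde A3 with an alkenyl iodide at C1. In the forward direction CrCl2 with catalytic NiCl2 would convert the C–I bond into an alkenylchromium species that adds to the C6 aldehyde and closes the ring (Nozaki–Hiyama–Kishi). In its favour, the conditions tolerate oxiranes, esters and silyl ethers, and there is no regiochemical question. C3, C4 and C5 would be made beforehand by acyclic asymmetric reactions with well-understood control, so on absolute configuration it stands on firmer ground than an untested catalytic cycloaddition. Against it, C6 is created in the ring closure next to the quaternary oxirane carbon under substrate control with no clear bias for the required face, and a wrong epimer would cost an oxidation and a reduction. A3 combines an α,α-disubstituted epoxy aldehyde with a tetrasubstituted iodo-diene of fixed geometry and needs a long linear sequence. Chromium is used in excess, and the tert-butyl ester again asks for acid at the end. The chosen strategy sets C3 and C6 together under catalyst control and reaches its cyclisation partners in two and four steps.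

Alternative 3: The C2–C3 ring bond and the C1–alkenyl bond are cut, leading from A7 to the alkynal A5 and (E)-hept-1-enylboronic acid A6. In the forward direction Pd(PPh3)4 would mediate trans addition across the alkyne: the alkenyl group goes to C1 and C2 attacks the C3 aldehyde, closing the ring with an endocyclic tetrasubstituted alkene and the C3 carbinol. In its favour, ring closure, placement of the substituents on the alkene and attachment of the heptenyl chain happen in one step, and the regiochemistry is fixed by the tether. The oxirane is already present, so no alkene has to be selected for oxidation. On these two points it is stronger than the chosen route. Against it, the C3 configuration is set by substrate control next to the oxirane, where Felkin-type and chelation models point to different faces. A5 is an α-epoxy aldehyde with an epimerisable centre and needs C4, C5 (quaternary) and C6 assembled in an open chain. Alkenylboronic acids are also less secure than arylboronic acids in this kind of cyclisation, since protodeboronation and direct 1,2-addition compete. The chosen strategy is shorter and makes both carbinol centres in the step that makes the ring.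

Key step: step 7

Assumption: the catalyst from (S)-α,α-diphenylprolinol is taken to give 15 in the configuration drawn (formyl-bound complex, diene approaching in exo orientation the face not covered by the phenyl group); should the adduct prove to be the mirror image, the catalyst from (R)-α,α-diphenylprolinol is used and nothing else changes.

## Route

Step 1
Reactants: 1 (E)-oct-2-enal
Product: 2 (3E)-1,1-dibromonona-1,3-diene
Conditions: CBr4, PPh3, CH2Cl2, 0 °C
Reagents that add atoms: carbon tetrabromide, BrC(Br)(Br)Br
Why: Corey–Fuchs dibromo-olefination; the ylide Ph3P=CBr2 formed from CBr4 and PPh3 reacts with the aldehyde in a Wittig reaction, and the E alkene of 1 is not touched.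

Step 2
Reactants: 2 (3E)-1,1-dibromonona-1,3-diene
Product: 5 (4E)-dec-4-en-2-ynal, via lithium (3E)-non-3-en-1-yn-1-ide 3 (not isolated), via lithium hemiaminal alkoxide 4 (not isolated)
Conditions: n-BuLi (2.1 equiv), THF, −78 °C; DMF, −78 to 0 °C; inverse quench into cold aq. KH2PO4
Reagents that add atoms: N,N-dimethylformamide, CN(C)C=O
Why: Second stage of the Corey–Fuchs sequence; bromine–lithium exchange, loss of LiBr with a 1,2-hydrogen shift and deprotonation give acetylide 3, which adds to DMF. The adduct 4 is stable until the buffered inverse quench, which releases the ynal while keeping dimethylamine protonated so that it cannot add to the triple bond.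

Step 3
Reactants: 6 pent-4-enal
Product: 7 (E)-N-cyclohexylpent-4-en-1-imine
Conditions: c-C6H11NH2, MgSO4, Et2O, 0 °C to rt
Reagents that add atoms: cyclohexylamine, NC1CCCCC1
Why: Condensation of an unhindered aldehyde with a primary amine with removal of water; the imine is an enolate precursor that cannot condense with itself.

Step 4
Reactants: 7 (E)-N-cyclohexylpent-4-en-1-imine; 8 2-(tert-butyldimethylsilyloxy)acetaldehyde
Product: 11 (2E)-4-(tert-butyldimethylsilyloxy)-2-(prop-2-enyl)but-2-enal, via lithiated imine 9 (not isolated), via lithium aldolate 10 (not isolated)
Conditions: LiN(iPr)2, THF, −78 to 0 °C; 8, −78 °C; aq. (CO2H)2, THF, 0 °C to rt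
Reagents that add atoms: water, O
Why: Directed aldol condensation of a metalated aldimine; the aza-enolate 9 adds to the more electrophilic α-silyloxy aldehyde 8 at low temperature. Mild acid then hydrolyses the imine and dehydrates the aldol by way of the enamine to the conjugated enal, with the formyl group trans to CH2OTBS (thermodynamic E isomer), and the primary silyl ether tolerates dilute oxalic acid.

Step 5
Reactants: 11 (2E)-4-(tert-butyldimethylsilyloxy)-2-(prop-2-enyl)but-2-enal; 12 methyl methacrylate
Product: 13 methyl (2E,5E)-7-(tert-butyldimethylsilyloxy)-5-formyl-2-methylhepta-2,5-dienoate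
Conditions: 12 (10 equiv), second-generation Hoveyda–Grubbs catalyst (H2IMes)Cl2Ru=CH(2-iPrOC6H4) (5 mol%), 1,4-benzoquinone (10 mol%), CH2Cl2, 40 °C
Reagents that add atoms: none
Why: Olefin cross-metathesis of a terminal alkene with a 1,1-disubstituted acrylate; the methacrylate does not homodimerise, the trisubstituted product does not re-enter the cycle, and the ester ends up trans to the chain (E) for steric reasons. The conjugated enal alkene is inert, and benzoquinone suppresses migration of the skipped alkene.

Step 6
Reactants: 13 methyl (2E,5E)-7-(tert-butyldimethylsilyloxy)-5-formyl-2-methylhepta-2,5-dienoate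
Product: 14 (1E,3E)-1,4-bis(tert-butyldimethylsilyloxy)-2-[(2E)-3-(methoxycarbonyl)but-2-enyl]buta-1,3-diene
Conditions: TBSOTf (1.2 equiv), Et3N, CH2Cl2, −78 to 0 °C; pentane/aq. NaHCO3 work-up
Reagents that add atoms: tert-butyldimethylsilyl trifluoromethanesulfonate, CC(C)(C)[Si](C)(C)OS(=O)(=O)C(F)(F)F
Why: Soft enolisation of an enal to a silyl dienol ether; O-silylation gives an oxocarbenium ion that the amine deprotonates at the γ-carbon. The s-trans enal places the new silyloxy group trans to the chain (1E), and the γ-silyloxy group should turn away from the substituent on the neighbouring sp2 carbon to avoid allylic 1,3-strain (3E); the ester is not enolised under these conditions.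

Step 7
Reactants: 5 (4E)-dec-4-en-2-ynal; 14 (1E,3E)-1,4-bis(tert-butyldimethylsilyloxy)-2-[(2E)-3-(methoxycarbonyl)but-2-enyl]buta-1,3-diene
Product: 15 (3R,6S)-3,6-bis(tert-butyldimethylsilyloxy)-1-[(E)-hept-1-enyl]-5-[(2E)-3-(methoxycarbonyl)but-2-enyl]cyclohexa-1,4-diene-2-carbaldehyde (ring numbering of this text; both silyloxy groups on one face)
Conditions: N-protonated (S)-B-(2-methylphenyl)-diphenylprolinol oxazaborolidine triflimide (20 mol%; from (S)-α,α-diphenylprolinol, (2-MeC6H4)B(OH)2 and HNTf2, oxazaborolidine in slight excess), CH2Cl2, −78 °C; Et3N quench at −78 °C
Reagents that add atoms: none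
Why: The boron of the cationic oxazaborolidine binds the formyl oxygen of 5 anti to the alkyne and lowers the LUMO of the conjugated triple bond; 14 then adds in a concerted but asynchronous normal-demand [4+2] cycloaddition in which the C1–C6 bond (from the β-carbon of the ynal) runs ahead of the C2–C3 bond. The closest known reaction type is the oxazaborolidinium-catalysed Diels–Alder reaction of α,β-unsaturated and acetylenic aldehydes with silyloxy dienes. The six-membered ring is closed by this intermolecular suprafacial–suprafacial [4π+2π] addition, both ring bonds forming in the one step. C3 and C6 arise from the two enol-ether termini, and because both silyloxy groups are outside substituents of the E,E diene and the addition is suprafacial on the diene, they must end up cis. Their absolute configuration is set by the catalyst: in the formyl-bound complex one face of the ynal lies over a phenyl group of the prolinol unit, and the diene approaches the open face with its C4–C5 unit turned away from the carbonyl oxygen (exo). The step needs para regioselectivity, which the alkyl group on C5 supplies (attack through the terminus next to it leaves positive charge on the alkyl-bearing carbon and on the far oxygen-bearing carbon), and chemoselectivity for the triple bond over the formyl group and the remote alkene, which follows from conjugation and from the bulk of the silyl enol ethers. No second addition is expected because the new C1=C2 bond is tetrasubstituted. The adduct is quenched cold with amine and used at once, since loss of silanol would give an arene.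

Step 8
Reactants: 15 the cycloadduct of step 7
Product: 16 (3S,4R,5R,6R)-4,5-epoxide of 15: 3,6-bis(tert-butyldimethylsilyloxy)-4,5-epoxy-1-[(E)-hept-1-enyl]-5-[(2E)-3-(methoxycarbonyl)but-2-enyl]cyclohex-1-ene-2-carbaldehyde, oxirane oxygen trans to both silyloxy groups
Conditions: DMDO (1.1 equiv, acetone solution), CH2Cl2, −40 to 0 °C
Reagents that add atoms: dimethyldioxirane, CC1(C)OO1
Why: Electrophilic epoxidation by a dioxirane (concerted spiro oxygen transfer); C4=C5 is the only isolated, ring-bound trisubstituted alkene, whereas C1=C2 and the heptenyl alkene form an electron-poor dienal, the heptenyl alkene is in addition trans-disubstituted (slow with dioxiranes) and the enoate alkene is deactivated by its ester. The two bulky silyloxy groups cover one face, so oxygen is delivered to the other, which sets C4 and C5 trans to both carbinol oxygens. The neutral medium avoids loss of silanol to an arene and Baeyer–Villiger oxidation of the formyl group, which is why a peracid is not used.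

Step 9
Reactants: 16 the epoxy aldehyde of step 8
Product: 17 (3S,4R,5R,6R)-epoxy alcohol: methyl (2E)-4-[3,6-bis(tert-butyldimethylsilyloxy)-4,5-epoxy-1-[(E)-hept-1-enyl]-2-(hydroxymethyl)cyclohex-1-en-5-yl]-2-methylbut-2-enoate
Conditions: NaBH4, CeCl3·7H2O, MeOH/THF, −78 °C
Reagents that add atoms: none
Why: Luche reduction; the cerium-modified borohydride adds 1,2 to the conjugated aldehyde at low temperature and leaves the enoate ester, the oxirane and the silyl ethers alone, and no stereocentre is formed.

Step 10
Reactants: 17 the epoxy alcohol of step 9
Product: 18 (3S,4R,5R,6R)-bis(silyl ether) acid: (2E)-4-[3,6-bis(tert-butyldimethylsilyloxy)-4,5-epoxy-1-[(E)-hept-1-enyl]-2-(hydroxymethyl)cyclohex-1-en-5-yl]-2-methylbut-2-enoic acid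
Conditions: LiOH·H2O, THF/MeOH/H2O, 0 °C to rt; aq. NaH2PO4
Reagents that add atoms: lithium hydroxide, [Li+].[OH-]
Why: Saponification by acyl–oxygen cleavage; both secondary carbinols are still silylated, so no alkoxide sits next to the oxirane and epoxide migration of the Payne type cannot start. A silyl shift from the C3 oxygen to the primary hydroxyl would be without consequence because all silyl groups are removed in step 11.

Step 11
Reactants: 18 the bis(silyl ether) acid of step 10
Product: 19 target, (2E)-4-[(1S,2R,5S,6R)-3-[(E)-hept-1-enyl]-2,5-dihydroxy-4-(hydroxymethyl)-7-oxabicyclo[4.1.0]hept-3-en-1-yl]-2-methylbut-2-enoic acid, (3S,4R,5S,6R) in the ring numbering of this text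
Conditions: HF·pyridine, pyridine, THF, 0 °C to rt; pH 5 buffer work-up
Reagents that add atoms: none
Why: Fluoride-driven cleavage of the two secondary silyl ethers (strong Si–F bond) in a pyridine-buffered medium that is neither basic enough for epoxide migration nor acidic enough to open the oxirane or ionise the C6 carbinol; no stereocentre is touched.

## Compound list

1 | (E)-oct-2-enal | CCCCC/C=C/C=O | starting material
2 | (3E)-1,1-dibromonona-1,3-diene | CCCCC/C=C/C=C(Br)Br | intermediate
3 | lithium (3E)-non-3-en-1-yn-1-ide (not isolated) | CCCCC/C=C/C#C[Li] | intermediate
4 | lithium (4E)-1-(dimethylamino)dec-4-en-2-yn-1-olate (not isolated) | CCCCC/C=C/C#CC(O[Li])N(C)C | intermediate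
5 | (4E)-dec-4-en-2-ynal | CCCCC/C=C/C#CC=O | intermediate
6 | pent-4-enal | C=CCCC=O | starting material
7 | (E)-N-cyclohexylpent-4-en-1-imine | C=CCC/C=N/C1CCCCC1 | intermediate
8 | 2-(tert-butyldimethylsilyloxy)acetaldehyde | O=CCO[Si](C)(C)C(C)(C)C | starting material
9 | lithiated imine of 7, 1-azaallyl lithium, geometry not defined (not isolated) | C=CCC=CN([Li])C1CCCCC1 | intermediate
10 | lithium 1-(tert-butyldimethylsilyloxy)-3-[(cyclohexylimino)methyl]hex-5-en-2-olate, mixture of diastereomers (not isolated) | C=CCC(C=NC1CCCCC1)C(O[Li])CO[Si](C)(C)C(C)(C)C | intermediate
11 | (2E)-4-(tert-butyldimethylsilyloxy)-2-(prop-2-enyl)but-2-enal | O=C/C(CC=C)=C/CO[Si](C)(C)C(C)(C)C | intermediate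
12 | methyl methacrylate | C=C(C)C(=O)OC | starting material
13 | methyl (2E,5E)-7-(tert-butyldimethylsilyloxy)-5-formyl-2-methylhepta-2,5-dienoate | O=C/C(C/C=C(\C)C(=O)OC)=C/CO[Si](C)(C)C(C)(C)C | intermediate
14 | (1E,3E)-1,4-bis(tert-butyldimethylsilyloxy)-2-[(2E)-3-(methoxycarbonyl)but-2-enyl]buta-1,3-diene | CC(C)(C)[Si](C)(C)O/C=C/C(C/C=C(\C)C(=O)OC)=C/O[Si](C)(C)C(C)(C)C | intermediate
15 | (3R,6S)-cis-3,6-bis(silyloxy)cyclohexa-1,4-diene-2-carbaldehyde with C1 heptenyl and C5 side chain | CCCCC/C=C/C1=C(C=O)[C@H](O[Si](C)(C)C(C)(C)C)C=C(C/C=C(\C)C(=O)OC)[C@@H]1O[Si](C)(C)C(C)(C)C | intermediate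
16 | (3S,4R,5R,6R)-epoxy aldehyde, oxirane trans to both silyloxy groups | CCCCC/C=C/C1=C(C=O)[C@H](O[Si](C)(C)C(C)(C)C)[C@H]2O[C@@]2(C/C=C(\C)C(=O)OC)[C@@H]1O[Si](C)(C)C(C)(C)C | intermediate
17 | (3S,4R,5R,6R)-epoxy alcohol, methyl ester, bis(silyl ether) | CCCCC/C=C/C1=C(CO)[C@H](O[Si](C)(C)C(C)(C)C)[C@H]2O[C@@]2(C/C=C(\C)C(=O)OC)[C@@H]1O[Si](C)(C)C(C)(C)C | intermediate
18 | (3S,4R,5R,6R)-epoxy alcohol, carboxylic acid, bis(silyl ether) | CCCCC/C=C/C1=C(CO)[C@H](O[Si](C)(C)C(C)(C)C)[C@H]2O[C@@]2(C/C=C(\C)C(=O)O)[C@@H]1O[Si](C)(C)C(C)(C)C | intermediate
19 | (2E)-4-[(1S,2R,5S,6R)-3-[(E)-hept-1-enyl]-2,5-dihydroxy-4-(hydroxymethyl)-7-oxabicyclo[4.1.0]hept-3-en-1-yl]-2-methylbut-2-enoic acid | CCCCC/C=C/C1=C(CO)[C@H](O)[C@H]2O[C@@]2(C/C=C(\C)C(=O)O)[C@@H]1O | target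

## Step count and least certain steps

Total step count: 11. Longest linear sequence: 9 steps (6 to 19, steps 3 to 11); the ynal branch (steps 1 and 2) joins at step 7.

Step 7 (key step). Three things are most likely to go wrong:
- The internal enol-ether carbons of 14 may add to the activated formyl group (Mukaiyama-type aldol or oxa-[4+2]) in place of cycloaddition at the triple bond.
- The adduct may lose silanol under the acidic catalyst and aromatise.
- Face and orientation control may be incomplete. With a linear ynal the enantiomer depends both on the face attacked and on the exo or endo placement of the diene, and both termini of 14 are donors, so regiocontrol rests on the alkyl group alone.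

The fallback moves from one-point activation of an aldehyde to two-point activation of an acyl pyrazole. It sets out from acetylide 3 and diene 14 and comes back at 17. Acetylide 3 is quenched with CO2 to (E)-dec-4-en-2-ynoic acid F1, which is converted by way of its acid chloride with 3,5-dimethylpyrazole into 1-[(E)-dec-4-en-2-ynoyl]-3,5-dimethylpyrazole F2. F2 chelates a chiral copper Lewis acid (Cu(OTf)2 with a C2-symmetric bis(oxazoline) ligand, divalent copper, ligand enantiomer chosen to give the configuration drawn) and reacts with 14 to give the pyrazolide cycloadduct F3. This catalyst is less acidic, and the acyl group is not prone to 1,2-attack. DMDO then gives the pyrazolide epoxide F4, and NaBH4/CeCl3·7H2O reduces the acyl pyrazole directly to the primary alcohol 17.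

Step 8. The dioxirane may fail to distinguish C4=C5, which is slowed by two allylic oxygens, from the heptenyl alkene of the dienal, giving a side-chain epoxide or double oxidation. The fallback removes the competing alkene from the substrate and attaches it after the oxidation. It sets out from diene 14 and comes back at 16. 3-Bromoprop-2-yn-1-ol F5 is oxidised with MnO2 to 3-bromopropynal F6, which takes the place of 5 in the cycloaddition of step 7 and gives the bromo cycloadduct F7. DMDO gives the bromo epoxy aldehyde F8, which now has no second electron-rich alkene. Suzuki–Miyaura coupling of the β-bromo enal with (E)-hept-1-enylboronic acid F9 (Pd(PPh3)4, K3PO4, THF/H2O, rt) then gives 16.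

Step 6. The γ-deprotonation may place the silyloxy group inward (3Z isomer), because an electronic preference for a cis oxygen works against the allylic strain argument; the dienol ether may also hydrolyse on work-up. The fallback stops asking the enolisation for a single isomer and leaves the geometric sorting to the cycloaddition. It sets out from the isomer mixture of 14 and comes back at 15. The mixture is used in excess in step 7, where only the E,E isomer can reach the s-cis conformation and react, and the unreactive isomer is removed at the stage of 15. This fallback makes no new compound (F0).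

Step 11. Acid-promoted opening of the oxirane or ionisation at C6 may occur during the slow cleavage of the hindered C6 silyl ether. The fallback changes the order of the last two operations so that neither hydroxide nor HF meets the free epoxy triol acid. It sets out from 17 and comes back at 19. The silyl ethers of 17 are removed with TBAF buffered with AcOH to give the triol methyl ester F10, and the ester is then cleaved under neutral conditions with Me3SnOH in 1,2-dichloroethane to give 19.

## Further compounds

F1 | step 7 | (E)-dec-4-en-2-ynoic acid | CCCCC/C=C/C#CC(=O)O
F2 | step 7 | 1-[(E)-dec-4-en-2-ynoyl]-3,5-dimethylpyrazole | CCCCC/C=C/C#CC(=O)n1nc(C)cc1C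
F3 | step 7 | pyrazolide cycloadduct, acyl pyrazole analogue of 15 | CCCCC/C=C/C1=C(C(=O)n2nc(C)cc2C)[C@H](O[Si](C)(C)C(C)(C)C)C=C(C/C=C(\C)C(=O)OC)[C@@H]1O[Si](C)(C)C(C)(C)C
F4 | step 7 | pyrazolide epoxide, acyl pyrazole analogue of 16 | CCCCC/C=C/C1=C(C(=O)n2nc(C)cc2C)[C@H](O[Si](C)(C)C(C)(C)C)[C@H]3O[C@@]3(C/C=C(\C)C(=O)OC)[C@@H]1O[Si](C)(C)C(C)(C)C
F5 | step 8 | 3-bromoprop-2-yn-1-ol | OCC#CBr
F6 | step 8 | 3-bromopropynal | O=CC#CBr
F7 | step 8 | bromo cycloadduct, C1-bromo analogue of 15 | BrC1=C(C=O)[C@H](O[Si](C)(C)C(C)(C)C)C=C(C/C=C(\C)C(=O)OC)[C@@H]1O[Si](C)(C)C(C)(C)C
F8 | step 8 | bromo epoxy aldehyde, C1-bromo analogue of 16 | BrC1=C(C=O)[C@H](O[Si](C)(C)C(C)(C)C)[C@H]2O[C@@]2(C/C=C(\C)C(=O)OC)[C@@H]1O[Si](C)(C)C(C)(C)C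
F9 | step 8 | (E)-hept-1-enylboronic acid | CCCCC/C=C/B(O)O
F0 | step 6 | none | none
F10 | step 11 | triol methyl ester, methyl ester of 19 | CCCCC/C=C/C1=C(CO)[C@H](O)[C@H]2O[C@@]2(C/C=C(\C)C(=O)OC)[C@@H]1O
A1 | alternative 1 | benzene oxide with C1 methyl ester, C2 silyloxymethyl and C5 side chain as tert-butyl ester | COC(=O)C1=C[C@]2(C/C=C(\C)C(=O)OC(C)(C)C)O[C@@H]2C=C1CO[Si](C)(C)C(C)(C)C
A2 | alternative 1 | anti epoxy endoperoxide | COC(=O)C1=C(CO[Si](C)(C)C(C)(C)C)[C@H](O3)[C@H]2O[C@@]2(C/C=C(\C)C(=O)OC(C)(C)C)[C@@H]1O3
A3 | alternative 2 | open-chain epoxy aldehyde with C1 alkenyl iodide | CCCCC/C=C/C(I)=C(\CO[Si](C)(C)C(C)(C)C)[C@H](O[Si](C)(C)C(C)(C)C)[C@H]1O[C@@]1(C/C=C(\C)C(=O)OC(C)(C)C)C=O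
A4 | alternative 2 | C6-hydroxy bis(silyl ether) tert-butyl ester | CCCCC/C=C/C1=C(CO[Si](C)(C)C(C)(C)C)[C@H](O[Si](C)(C)C(C)(C)C)[C@H]2O[C@@]2(C/C=C(\C)C(=O)OC(C)(C)C)[C@@H]1O
A5 | alternative 3 | epoxy 5-alkynal with C6 silyl ether | O=C[C@H]1O[C@@]1(C/C=C(\C)C(=O)OC)[C@@H](C#CCO[Si](C)(C)C(C)(C)C)O[Si](C)(C)C(C)(C)C
A6 | alternative 3 | (E)-hept-1-enylboronic acid | CCCCC/C=C/B(O)O
A7 | alternative 3 | C3-hydroxy bis(silyl ether) methyl ester | CCCCC/C=C/C1=C(CO[Si](C)(C)C(C)(C)C)[C@H](O)[C@H]2O[C@@]2(C/C=C(\C)C(=O)OC)[C@@H]1O[Si](C)(C)C(C)(C)C
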